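**Strategy.** Ring A of torilin (C1–C5: C3 ketone, C4 methyl, C4=C5) is the aldol product of a 1,4-diketone, and a 2-ethylfuran is a masked 1,4-diketone. In that furan the carbons that become C5 (α) and C1 (β) are adjacent nucleophiles. The key step lets them add, in one gold-catalysed operation, to the two electrophilic termini C6 and C10 of hex-1-en-4-yn-3-one (C8 carbonyl), which closes the seven-membered ring C1, C5–C10 on the furan. The resulting enone then relays the stereochemistry: C10 by asymmetric conjugate reduction, C7 and C8 by carboxylation and chelation-controlled reduction, C1 by equilibration when the furan is unmasked to ring A.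

Key step: step 2

Numbering: carbon labels C1–C11 are guaiane numbers (ring A = C1–C5; seven-membered ring = C1, C5, C6, C7, C8, C9, C10; C11 = carbinol carbon on C7). Locants inside compound names belong to the ring system named.

Assumption: the facial sense of the CuH catalyst in step 3 is taken by analogy with 3-methylcycloalk-2-enones; if the first run gives the 4R ketone, the antipodal ligand is used.

Step 1
Reactants: 1 N-methoxy-N-methylacrylamide; 2 prop-1-ynylmagnesium bromide
Product: 3 hex-1-en-4-yn-3-one
Conditions: THF, −78 → −20 °C; inverse quench into cold 1 M HCl; kept as a solution in 1,2-dichloroethane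
Reagents that add atoms: none
Why: Weinreb ketone synthesis, in which the chelated tetrahedral intermediate prevents a second addition and collapses only on the acidic quench, which also protonates the liberated amine before it can add to the vinyl ketone.

Step 2
Reactants: 3 hex-1-en-4-yn-3-one; 4 2-ethylfuran
Product: 6 2-ethyl-4-methyl-7,8-dihydro-6H-cyclohepta[b]furan-6-one, via furyl ynone 5 (not isolated)
Conditions: AuCl3 (5 mol %), AgOTf (15 mol %), 4 (1.5 equiv), 1,2-dichloroethane, −20 → 50 °C
Reagents that add atoms: none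
Why: Trivalent gold first acts as a Lewis acid for the Friedel–Crafts conjugate addition of the free furan α-carbon (C5) to the unsubstituted vinyl terminus C6 of 3, the closest known reaction being the AuCl3-catalysed addition of 2-alkylfurans to methyl vinyl ketone. The same catalyst then activates the ynone of 5 for anti-hydroarylation by the furan β-carbon (C1) at the alkyne β-carbon C10, the closest known reaction being the gold-catalysed hydroarylation of alkynones and aryl alkynoates by electron-rich arenes. The seven-membered ring closes in the 7-endo-dig mode, and protodeauration leaves the C9=C10 enone conjugated to the furan. No stereocenter is formed, which is intended because C10 is set in step 3 under catalyst control. The step needs chemoselectivity between the two acceptor termini and regioselectivity on the furan: the α-position is the most nucleophilic site and the CH2 terminus the least hindered acceptor, so C5–C6 forms first, and once the chain sits on C5 only the neighbouring β-carbon can reach C10 through a seven-membered transition state. Attack at the substituted α-carbon (six-membered spiro closure) is expected to be reversible, and the alkyne carbon C9 is not electrophilic.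

Step 3
Reactants: 6 2-ethyl-4-methyl-7,8-dihydro-6H-cyclohepta[b]furan-6-one
Product: 7 (4S)-2-ethyl-4-methyl-4,5,7,8-tetrahydro-6H-cyclohepta[b]furan-6-one
Conditions: Cu(OAc)2·H2O (3 mol %), (R)-DTBM-SEGPHOS (3 mol %), (EtO)2MeSiH (2 equiv), t-BuOH (2 equiv), toluene, 0 °C → rt
Reagents that add atoms: none
Why: CuH-catalysed asymmetric conjugate reduction of a 3-methylcycloalk-2-enone, in which the ligand-bound copper hydride adds to one face of C10 (catalyst control) and t-BuOH protonates the copper enolate, so that the 4S centre (C10) is set.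

Step 4
Reactants: 7 (4S)-2-ethyl-4-methyl-4,5,7,8-tetrahydro-6H-cyclohepta[b]furan-6-one
Product: 8 methyl (4S)-2-ethyl-4-methyl-6-oxo-5,6,7,8-tetrahydro-4H-cyclohepta[b]furan-7-carboxylate (C7 epimers and enol)
Conditions: NaH (2.5 equiv), (MeO)2CO (5 equiv), MeOH (cat.), THF, reflux; AcOH quench
Reagents that add atoms: dimethyl carbonate, COC(=O)OC
Why: Claisen-type C-acylation under thermodynamic control, driven by deprotonation of the β-keto ester and directed to C7 because the C9 isomer would suffer allylic strain with the branched C10, as in the carbomethoxylation of 3-methylcyclohexanone at C6.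

Step 5
Reactants: 8 methyl (4S)-2-ethyl-4-methyl-6-oxo-5,6,7,8-tetrahydro-4H-cyclohepta[b]furan-7-carboxylate
Product: 9 methyl (4S,6R,7S)-2-ethyl-6-hydroxy-4-methyl-5,6,7,8-tetrahydro-4H-cyclohepta[b]furan-7-carboxylate
Conditions: Zn(BH4)2, Et2O, −20 → 0 °C; H2O
Reagents that add atoms: none
Why: Chelation-controlled reduction of a cyclic β-keto ester with dynamic resolution at C7: the zinc chelate delivers hydride syn to H7 (cis hydroxy ester), the C7 epimers interconvert through the enol, and the epimer whose open face is also anti to the C10 methyl should react faster, giving C10-methyl, C8-OH and C7-ester on one face.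

Step 6
Reactants: 9 methyl (4S,6R,7S)-2-ethyl-6-hydroxy-4-methyl-5,6,7,8-tetrahydro-4H-cyclohepta[b]furan-7-carboxylate
Product: 11 (4S,6R,7S)-2-ethyl-7-(2-hydroxypropan-2-yl)-4-methyl-5,6,7,8-tetrahydro-4H-cyclohepta[b]furan-6-ol, via methyl ketone 10 (not isolated)
Conditions: MeMgBr (5 equiv), THF, −20 °C → rt; aqueous work-up
Reagents that add atoms: methylmagnesium bromide, C[Mg]Br
Why: Double Grignard addition to the ester through ketone 10 builds the C11 carbinol, while the magnesium alkoxide at C8 suppresses enolization at C7, so that no stereocenter is touched.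

Step 7
Reactants: 11 (4S,6R,7S)-2-ethyl-7-(2-hydroxypropan-2-yl)-4-methyl-5,6,7,8-tetrahydro-4H-cyclohepta[b]furan-6-ol
Product: 12 acetonide of 11 (2,2,4,4-tetramethyl-1,3-dioxane cis-fused at C7–C8, bridging the C8 oxygen and the C11 oxygen)
Conditions: Me2C(OMe)2, PPTS (cat.), CH2Cl2, rt
Reagents that add atoms: 2,2-dimethoxypropane, COC(C)(C)OC
Why: Acid-catalysed transacetalization of the cis-1,3-diol gives a six-membered acetonide that keeps both hydroxyl groups from trapping the intermediates of the furan oxidation.

Step 8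
Reactants: 12 acetonide of 11
Product: 13 Z-enedione (cycloheptanone with C5 ketone, exocyclic (Z)-C1=C2H–C3(=O)–CH2CH3 at C1, (S)-methyl at C10, acetonide retained)
Conditions: NBS (1.05 equiv), NaHCO3, acetone/H2O (10:1), −15 °C
Reagents that add atoms: water, O
Why: Oxidative ring opening of a 2,3,5-trialkylfuran (bromonium attack at an α-carbon, addition of water, loss of HBr) unmasks the 1,4-dicarbonyl unit as its Z-enedione under buffered conditions that spare the acetonide.

Step 9
Reactants: 13 Z-enedione
Product: 14 saturated 1,4-diketone (C5 ring ketone, 2-oxobutyl chain on C1, mixture of C1 epimers)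
Conditions: H2 (1 atm), Pd/C, EtOAc, rt
Reagents that add atoms: none
Why: Catalytic hydrogenation takes the electron-poor enedione alkene far faster than any other group, and the new C1 centre, being α to the C5 ketone, is left to equilibrate in the next step.

Step 10
Reactants: 14 saturated 1,4-diketone
Product: 16 (1R,7S,8R,10S)-8,11-dihydroxyguai-4-en-3-one acetonide, via aldol adduct 15 (not isolated)
Conditions: KOH, MeOH/H2O, 60 °C
Reagents that add atoms: none
Why: Intramolecular aldol condensation of a 1,4-diketone (the C4 enolate of the ethyl ketone adds to C5 and adduct 15 dehydrates by E1cB to the tetrasubstituted C4=C5 enone), while the base-labile C1 centre should settle in the more stable epimer with C2 trans to the C10 methyl, which is 1R.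

Step 11
Reactants: 16 (1R,7S,8R,10S)-8,11-dihydroxyguai-4-en-3-one acetonide
Product: 17 (5S,6R,8S,8aR)-6-hydroxy-5-(2-hydroxypropan-2-yl)-3,8-dimethyl-4,5,6,7,8,8a-hexahydroazulen-2(1H)-one
Conditions: AcOH/H2O (4:1), 40 °C
Reagents that add atoms: none
Why: Mild acid-catalysed acetal hydrolysis frees the diol without ionizing the tertiary alcohol or moving the enone.

Step 12
Reactants: 17 (5S,6R,8S,8aR)-6-hydroxy-5-(2-hydroxypropan-2-yl)-3,8-dimethyl-4,5,6,7,8,8a-hexahydroazulen-2(1H)-one; 18 angelic acid
Product: 20 (5S,6R,8S,8aR)-5-(2-hydroxypropan-2-yl)-3,8-dimethyl-2-oxo-1,2,4,5,6,7,8,8a-octahydroazulen-6-yl (Z)-2-methylbut-2-enoate, via mixed anhydride 19 (not isolated)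
Conditions: 2,4,6-Cl3C6H2COCl, Et3N, toluene, rt; then 17, 80 °C
Reagents that add atoms: none
Why: Yamaguchi-type esterification through the hindered mixed anhydride acylates only the secondary C8 hydroxyl and, run without a nucleophilic catalyst, should keep the Z geometry of the angelate.

Step 13
Reactants: 20 (5S,6R,8S,8aR)-5-(2-hydroxypropan-2-yl)-3,8-dimethyl-2-oxo-1,2,4,5,6,7,8,8a-octahydroazulen-6-yl (Z)-2-methylbut-2-enoate
Product: 21 torilin
Conditions: Ac2O, DMAP (cat.), Et3N, CH2Cl2, 35 °C
Reagents that add atoms: acetic anhydride, CC(=O)OC(C)=O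
Why: DMAP-catalysed acylation through the N-acetylpyridinium ion is strong enough for the remaining tertiary alcohol and mild enough to leave the angelate and the C1 centre unchanged.

**Compound list**

1 | N-methoxy-N-methylacrylamide | C=CC(=O)N(C)OC | starting material
2 | prop-1-ynylmagnesium bromide | CC#C[Mg]Br | starting material
3 | hex-1-en-4-yn-3-one | C=CC(=O)C#CC | intermediate
4 | 2-ethylfuran | CCc1ccco1 | starting material
5 | 1-(5-ethylfuran-2-yl)hex-4-yn-3-one | CCc1ccc(CCC(=O)C#CC)o1 | intermediate
6 | 2-ethyl-4-methyl-7,8-dihydro-6H-cyclohepta[b]furan-6-one | O=C1C=C(C)c2cc(CC)oc2CC1 | intermediate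
7 | (4S)-2-ethyl-4-methyl-4,5,7,8-tetrahydro-6H-cyclohepta[b]furan-6-one | O=C1C[C@H](C)c2cc(CC)oc2CC1 | intermediate
8 | methyl (4S)-2-ethyl-4-methyl-6-oxo-5,6,7,8-tetrahydro-4H-cyclohepta[b]furan-7-carboxylate (C7 epimers) | O=C1C[C@H](C)c2cc(CC)oc2CC1C(=O)OC | intermediate
9 | methyl (4S,6R,7S)-2-ethyl-6-hydroxy-4-methyl-5,6,7,8-tetrahydro-4H-cyclohepta[b]furan-7-carboxylate | O[C@@H]1C[C@H](C)c2cc(CC)oc2C[C@@H]1C(=O)OC | intermediate
10 | 1-[(4S,6R,7S)-2-ethyl-6-hydroxy-4-methyl-5,6,7,8-tetrahydro-4H-cyclohepta[b]furan-7-yl]ethan-1-one (present as its magnesium alkoxide) | O[C@@H]1C[C@H](C)c2cc(CC)oc2C[C@@H]1C(C)=O | intermediate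
11 | (4S,6R,7S)-2-ethyl-7-(2-hydroxypropan-2-yl)-4-methyl-5,6,7,8-tetrahydro-4H-cyclohepta[b]furan-6-ol | O[C@@H]1C[C@H](C)c2cc(CC)oc2C[C@@H]1C(C)(C)O | intermediate
12 | acetonide of 11 (1,3-dioxane cis-fused at C7–C8) | O1[C@@H]2C[C@H](C)c3cc(CC)oc3C[C@@H]2C(C)(C)OC1(C)C | intermediate
13 | Z-enedione from furan opening of 12 (C5 ketone, (Z)-2-oxobutylidene at C1) | O1[C@@H]2C[C@H](C)/C(=C/C(=O)CC)C(=O)C[C@@H]2C(C)(C)OC1(C)C | intermediate
14 | saturated 1,4-diketone (2-oxobutyl at C1, C1 epimers) | O1[C@@H]2C[C@H](C)C(CC(=O)CC)C(=O)C[C@@H]2C(C)(C)OC1(C)C | intermediate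
15 | aldol adduct (ring A closed, C5 tertiary alcohol, C4 methine) | O1[C@@H]2C[C@H](C)C3CC(=O)C(C)C3(O)C[C@@H]2C(C)(C)OC1(C)C | intermediate
16 | (1R,7S,8R,10S)-8,11-dihydroxyguai-4-en-3-one acetonide | O1[C@@H]2C[C@H](C)[C@H]3CC(=O)C(C)=C3C[C@@H]2C(C)(C)OC1(C)C | intermediate
17 | (5S,6R,8S,8aR)-6-hydroxy-5-(2-hydroxypropan-2-yl)-3,8-dimethyl-4,5,6,7,8,8a-hexahydroazulen-2(1H)-one | O[C@@H]1C[C@H](C)[C@H]2CC(=O)C(C)=C2C[C@@H]1C(C)(C)O | intermediate
18 | angelic acid, (Z)-2-methylbut-2-enoic acid | C/C=C(/C)C(=O)O | starting material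
19 | (Z)-2-methylbut-2-enoic 2,4,6-trichlorobenzoic anhydride | C/C=C(/C)C(=O)OC(=O)c1c(Cl)cc(Cl)cc1Cl | intermediate
20 | (5S,6R,8S,8aR)-5-(2-hydroxypropan-2-yl)-3,8-dimethyl-2-oxo-1,2,4,5,6,7,8,8a-octahydroazulen-6-yl (Z)-2-methylbut-2-enoate | C/C=C(/C)C(=O)O[C@@H]1C[C@H](C)[C@H]2CC(=O)C(C)=C2C[C@@H]1C(C)(C)O | intermediate
21 | torilin, (5S,6R,8S,8aR)-5-(2-acetoxypropan-2-yl)-3,8-dimethyl-2-oxo-1,2,4,5,6,7,8,8a-octahydroazulen-6-yl (Z)-2-methylbut-2-enoate | C/C=C(/C)C(=O)O[C@@H]1C[C@H](C)[C@H]2CC(=O)C(C)=C2C[C@@H]1C(C)(C)OC(C)=O | target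

**Total step count:** 13. **Longest linear sequence:** 13 steps (1 → 21).

**Steps most likely to fail**

Step 2. The intermolecular addition may not discriminate between the vinyl and the alkynyl terminus of 3. The substituted furan α-carbon may be attacked in place of the β-carbon, leading to spirocyclization and ring opening. The strained 7-endo-dig closure may also stall at 5. The fallback sets out from 4 and comes back at 6. Friedel–Crafts conjugate addition of 4 to methyl vinyl ketone (BF3·OEt2, CH2Cl2, −40 °C) should give 4-(5-ethylfuran-2-yl)butan-2-one F1. Claisen condensation at its methyl group with ethyl acetate (NaH, THF) should give 6-(5-ethylfuran-2-yl)hexane-2,4-dione F2. Acid-mediated cyclodehydration of F2 (p-TsOH, toluene, reflux with removal of water) should then close the C1–C10 bond at the furan β-carbon through a flexible saturated tether and return to 6.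

Step 3. Hydride transfer to C10 may be slow because the β-carbon is conjugated to the electron-rich furan, and facial discrimination may be poor. The fallback sets out from 6 and comes back at 7. CBS reduction ((S)-Me-CBS, BH3·SMe2, THF, −20 °C) should give (6R)-2-ethyl-4-methyl-7,8-dihydro-6H-cyclohepta[b]furan-6-ol F3. Hydroxyl-directed hydrogenation ([Ir(cod)(PCy3)(py)]PF6, H2, CH2Cl2) delivers hydrogen to C10 on the face of the hydroxyl group and should give (4S,6R)-2-ethyl-4-methyl-5,6,7,8-tetrahydro-4H-cyclohepta[b]furan-6-ol F4. Oxidation with DMP removes the relay stereocenter and returns 7.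

Step 5. The C7 epimers of 8 may not equilibrate fast enough under the reduction conditions, so that hydride attack on the slower epimer erodes the diastereomer ratio. The fallback sets out from 8 and comes back at 11. Hydrogenation with dynamic kinetic resolution (RuCl2[(S)-BINAP], H2, 50 atm, CH2Cl2/MeOH, 50 °C) fixes C7 under catalyst control and should give the trans product methyl (4S,6S,7S)-2-ethyl-6-hydroxy-4-methyl-5,6,7,8-tetrahydro-4H-cyclohepta[b]furan-7-carboxylate F5. MeMgBr should convert it into (4S,6S,7S)-2-ethyl-7-(2-hydroxypropan-2-yl)-4-methyl-5,6,7,8-tetrahydro-4H-cyclohepta[b]furan-6-ol F6. DMP should oxidize the secondary alcohol to (4S,7R)-2-ethyl-7-(2-hydroxypropan-2-yl)-4-methyl-4,5,7,8-tetrahydro-6H-cyclohepta[b]furan-6-one F7. LiBH(s-Bu)3 (THF, −78 °C) then attacks from the face opposite to the C7 substituent and the C10 methyl, which should give 11.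

Further compounds
F1 | step 2 | 4-(5-ethylfuran-2-yl)butan-2-one | CCc1ccc(CCC(C)=O)o1
F2 | step 2 | 6-(5-ethylfuran-2-yl)hexane-2,4-dione | CCc1ccc(CCC(=O)CC(C)=O)o1
F3 | step 3 | (6R)-2-ethyl-4-methyl-7,8-dihydro-6H-cyclohepta[b]furan-6-ol | O[C@H]1C=C(C)c2cc(CC)oc2CC1
F4 | step 3 | (4S,6R)-2-ethyl-4-methyl-5,6,7,8-tetrahydro-4H-cyclohepta[b]furan-6-ol | O[C@H]1C[C@H](C)c2cc(CC)oc2CC1
F5 | step 5 | methyl (4S,6S,7S)-2-ethyl-6-hydroxy-4-methyl-5,6,7,8-tetrahydro-4H-cyclohepta[b]furan-7-carboxylate | O[C@H]1C[C@H](C)c2cc(CC)oc2C[C@@H]1C(=O)OC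
F6 | step 5 | (4S,6S,7S)-2-ethyl-7-(2-hydroxypropan-2-yl)-4-methyl-5,6,7,8-tetrahydro-4H-cyclohepta[b]furan-6-ol | O[C@H]1C[C@H](C)c2cc(CC)oc2C[C@@H]1C(C)(C)O
F7 | step 5 | (4S,7R)-2-ethyl-7-(2-hydroxypropan-2-yl)-4-methyl-4,5,7,8-tetrahydro-6H-cyclohepta[b]furan-6-one | O=C1C[C@H](C)c2cc(CC)oc2C[C@@H]1C(C)(C)O
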